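## Retrosynthetic overview

1. 15 ⇒ alkenyl triflate 14 (C4 methyl by Stille coupling) ⇒ ring A o-quinone 13 + dienyl triflate 7 by hetero-Diels–Alder; the 1,4-dioxane (C1–O3, C5–O2) is the last ring formed.
2. 13 ⇐ 6-oxo catechol 12 ⇐ celastrol 8 by esterification, reductive acetylation, C6 oxidation and deacetylation; triterpene rings A–E are taken intact.
3. 7 ⇐ hydroazulenone 6; key bond C1–C2: the β-carbon of the C4 ketone (a homoenolate released from cyclopropanol 5) is joined to the vinyl triflate carbon that was the ring ketone.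
4. 5 ⇐ β-keto ester 3 ⇐ one-carbon ring expansion of cis-dihydrocarvone 2 ⇐ (S)-carvone 1 (C7 from carvone, C10 from the enzymatic reduction).
5. Ring order: seven-membered carbocycle → cyclopentene → 1,4-dioxane onto the preformed pentacycle.

Numbering: guaiane numbering for the sesquiterpene half (C1/C5 ring fusion, C4 carries the vinylic methyl, C7 the isopropenyl, C10 the secondary methyl); friedelane numbering for the triterpene half.

Assumption: celastrol, a plant isolate sold in bulk, is accepted as the commercial source of the friedelane pentacycle; the sesquiterpene half is built from (S)-carvone.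

## Route

Step 1
Reactants: 1 (S)-(+)-carvone
Product: 2 (2R,5S)-dihydrocarvone
Conditions: ene-reductase OYE2, NADP+ (cat.), glucose dehydrogenase, D-glucose, phosphate buffer pH 7.0, 30 °C, 6 h
Reagents that add atoms: none
Why: Old-yellow-enzyme conjugate reduction of the enone delivers hydride to C3 and protonates C2 from one enzyme-fixed face whatever the C5 configuration, which gives the cis (2R,5S) ketone that trans-selective chemical conjugate reduction does not give.

Step 2
Reactants: 2 (2R,5S)-dihydrocarvone
Product: 3 cycloheptanone β-keto ester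
Conditions: ethyl diazoacetate, BF3·OEt2, Et2O, −20 → 0 °C
Reagents that add atoms: ethyl diazoacetate, CCOC(=O)C=[N+]=[N-]
Why: Lewis-acid-promoted diazoacetate homologation (Tiffeneau–Demjanov-type ring expansion) with migration of the less substituted α-CH2 inserts the CH(CO2Et) carbon (future C5, carrying future C4) between C=O and CH2, leaves both stereocentres untouched, and gives a product that enolises only towards the ester, which shields the α-methyl centre.

Step 3
Reactants: 3 cycloheptanone β-keto ester
Product: 4 β-triflyloxy enoate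
Conditions: Tf2O, iPr2NEt, CH2Cl2, −78 °C
Reagents that add atoms: triflic anhydride, O=S(=O)(OS(=O)(=O)C(F)(F)F)C(F)(F)F
Why: O-sulfonylation of the β-keto ester enol (enol triflate formation) turns the ketone carbon (future C1) into a vinyl electrophile without touching a stereocentre.

Step 4
Reactants: 4 β-triflyloxy enoate
Product: 5 cyclopropanol vinyl triflate
Conditions: EtMgBr (2.5 equiv, slow addition), Ti(OiPr)4 (0.3 equiv), THF, 0 °C → rt; aq. NH4Cl
Reagents that add atoms: ethylmagnesium bromide, CC[Mg]Br
Why: Kulinkovich cyclopropanation, in which the titanacyclopropane made from EtMgBr and Ti(OiPr)4 adds twice to the ester carbonyl, converts the ester into a 1-substituted cyclopropanol (a latent homoenolate), while the tetrasubstituted enol triflate is too hindered for alkene exchange and does not couple with the low standing concentration of Grignard reagent without an iron or copper catalyst.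

Step 5
Reactants: 5 cyclopropanol vinyl triflate
Product: 6 hydroazulenone
Conditions: Pd(OAc)2 (5 mol%), XPhos (10 mol%), Cs2CO3, toluene, 60 °C
Reagents that add atoms: none
Why: Proposed new method: zerovalent palladium formed in the flask adds oxidatively into the vinyl C–OTf bond, the neighbouring cyclopropoxide replaces triflate on palladium, strain-driven β-carbon elimination opens the three-membered ring to a six-membered palladacyclic homoenolate, and C(sp3)–C(sp2) reductive elimination closes the cyclopentenone between C2 (β to the new C4 ketone, normally an acceptor position) and C1 (the former ketone carbon); the closest known reaction type is the intermolecular palladium-catalysed ring-opening cross-coupling of cyclopropanols with aryl and alkenyl halides, and no stereocentre is formed or disturbed.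

Step 6
Reactants: 6 hydroazulenone
Product: 7 dienyl triflate
Conditions: LiN(SiMe3)2, THF, −78 °C; PhNTf2, −78 → −20 °C; made just before step 11 and used at once
Reagents that add atoms: N-phenylbis(trifluoromethanesulfonimide), O=S(=O)(N(c1ccccc1)S(=O)(=O)C(F)(F)F)C(F)(F)F
Why: Kinetic α′-deprotonation of the cyclopentenone at C3 followed by O-triflation (enol triflate formation) gives the cross-conjugated diene with C3=C4 and C1=C5 regiospecifically, at a temperature where 1,5-hydrogen shifts of the cyclopentadiene do not occur.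

Step 7
Reactants: 8 celastrol
Product: 9 pristimerin
Conditions: Me3SiCHN2, PhMe/MeOH 4:1, 0 °C
Reagents that add atoms: (trimethylsilyl)diazomethane, C[Si](C)(C)C=[N+]=[N-]
Why: Diazoalkane esterification methylates the carboxylic acid chemoselectively, because the hydrogen-bonded enol of the quinone methide is far less acidic.

Step 8
Reactants: 9 pristimerin
Product: 10 pristimerol diacetate
Conditions: Zn dust, Ac2O, pyridine, AcOH (cat.), rt
Reagents that add atoms: acetic anhydride, CC(=O)OC(C)=O
Why: Reductive acetylation, in which zinc reduces the extended quinone methide (hydrogen added at C6) and the catecholate is trapped as the air-stable diacetate, aromatises ring A and exposes C6 as a CH2 group.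

Step 9
Reactants: 10 pristimerol diacetate
Product: 11 6-oxo catechol diacetate
Conditions: Rh2(cap)4 (1 mol%), t-BuOOH (70% aq., 5 equiv), NaHCO3, ClCH2CH2Cl, 40 °C
Reagents that add atoms: tert-butyl hydroperoxide, CC(C)(C)OO
Why: Peroxyl-radical allylic/benzylic oxidation (dirhodium caprolactamate with t-BuOOH) is selective for C6, the only CH2 that is both benzylic and allylic to C7=C8 (the other allylic positions are quaternary), and gives the 7-en-6-one.

Step 10
Reactants: 11 6-oxo catechol diacetate
Product: 12 6-oxo catechol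
Conditions: K2CO3, MeOH (degassed), Ar, 0 °C → rt; dilute HCl
Reagents that add atoms: none
Why: Base-catalysed methanolysis (transesterification) removes the two aryl acetates, the hindered methyl ester can only exchange methoxide for methoxide, and exclusion of air keeps the catechol from oxidising.

Step 11
Reactants: 12 6-oxo catechol; 7 dienyl triflate
Product: 14 cycloadduct alkenyl triflate, via o-quinone 13 (not isolated)
Conditions: Ag2O, Na2SO4, CH2Cl2, 0 °C, 20 min; filter cold under Ar; then 7 (1.5 equiv), −20 °C → rt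
Reagents that add atoms: none
Why: Ag2O dehydrogenates the catechol to the electron-poor o-quinone, which adds as a heterodiene (inverse-electron-demand hetero-Diels–Alder) across the tetrasubstituted C1=C5 bond of 7 because C3=C4 is deactivated by OTf; the nucleophilic terminus C1 bonds to O-3 (the phenoxide developing at O-2 is para to the C6 ketone), O-2 closes on C5, and approach anti to the pseudo-axial C10 methyl and the C7 isopropenyl sets the cis-dioxy C1/C5 ring fusion of the target.

Step 12
Reactants: 14 cycloadduct alkenyl triflate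
Product: 15 target CNP0317749.2
Conditions: Me4Sn, Pd(PPh3)4 (10 mol%), LiCl, THF, 65 °C
Reagents that add atoms: tetramethylstannane, C[Sn](C)(C)C
Why: Stille coupling of the alkenyl triflate (oxidative addition to zerovalent palladium, chloride exchange, tin-to-palladium methyl transfer, reductive elimination) installs the C4 methyl with the double bond fixed at C3=C4 and leaves ketone, ester, isopropenyl and all stereocentres unchanged.

## Compound list

1 | (S)-(+)-carvone, (5S)-2-methyl-5-(prop-1-en-2-yl)cyclohex-2-en-1-one | CC1=CC[C@@H](CC1=O)C(C)=C | starting material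
2 | (2R,5S)-2-methyl-5-(prop-1-en-2-yl)cyclohexan-1-one (cis-dihydrocarvone) | C[C@@H]1CC[C@@H](CC1=O)C(C)=C | intermediate
3 | ethyl (3R,6S)-3-methyl-2-oxo-6-(prop-1-en-2-yl)cycloheptane-1-carboxylate (C1 epimers and enol) | CCOC(=O)C1C[C@@H](C(C)=C)CC[C@@H](C)C1=O | intermediate
4 | ethyl (3R,6S)-3-methyl-6-(prop-1-en-2-yl)-2-(trifluoromethanesulfonyloxy)cyclohept-1-ene-1-carboxylate | CCOC(=O)C1=C(OS(=O)(=O)C(F)(F)F)[C@H](C)CC[C@H](C(C)=C)C1 | intermediate
5 | (4S,7R)-2-(1-hydroxycyclopropyl)-7-methyl-4-(prop-1-en-2-yl)cyclohept-1-en-1-yl trifluoromethanesulfonate | OC1(CC1)C2=C(OS(=O)(=O)C(F)(F)F)[C@H](C)CC[C@H](C(C)=C)C2 | intermediate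
6 | (4R,7S)-4-methyl-7-(prop-1-en-2-yl)-3,4,5,6,7,8-hexahydroazulen-1(2H)-one (guaiane numbering: 4-ketone, 1(5)-ene, 7S, 10R, no C4 methyl) | O=C1CCC2=C1C[C@@H](C(C)=C)CC[C@H]2C | intermediate
7 | (4R,7S)-4-methyl-7-(prop-1-en-2-yl)-3,4,5,6,7,8-hexahydroazulen-1-yl trifluoromethanesulfonate (guaiane numbering: 4-OTf, 1(5),3-diene) | FC(F)(F)S(=O)(=O)OC1=CCC2=C1C[C@@H](C(C)=C)CC[C@H]2C | intermediate
8 | celastrol, 3-hydroxy-2-oxo-24-nor-D:A-friedooleana-1(10),3,5,7-tetraen-29-oic acid, natural configuration | CC1=C(O)C(=O)C=C2C1=CC=C1[C@@]2(C)CC[C@@]2(C)[C@@H]3C[C@](C)(C(O)=O)CC[C@]3(C)CC[C@]12C | starting material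
9 | pristimerin, methyl ester of celastrol | CC1=C(O)C(=O)C=C2C1=CC=C1[C@@]2(C)CC[C@@]2(C)[C@@H]3C[C@](C)(C(=O)OC)CC[C@]3(C)CC[C@]12C | intermediate
10 | pristimerol diacetate, methyl 2,3-diacetoxy-24-nor-D:A-friedooleana-1,3,5(10),7-tetraen-29-oate | CC(=O)Oc1cc2c(c(C)c1OC(C)=O)CC=C1[C@@]2(C)CC[C@@]2(C)[C@@H]3C[C@](C)(C(=O)OC)CC[C@]3(C)CC[C@]12C | intermediate
11 | methyl 2,3-diacetoxy-6-oxo-24-nor-D:A-friedooleana-1,3,5(10),7-tetraen-29-oate | CC(=O)Oc1cc2c(c(C)c1OC(C)=O)C(=O)C=C1[C@@]2(C)CC[C@@]2(C)[C@@H]3C[C@](C)(C(=O)OC)CC[C@]3(C)CC[C@]12C | intermediate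
12 | methyl 2,3-dihydroxy-6-oxo-24-nor-D:A-friedooleana-1,3,5(10),7-tetraen-29-oate | Oc1cc2c(c(C)c1O)C(=O)C=C1[C@@]2(C)CC[C@@]2(C)[C@@H]3C[C@](C)(C(=O)OC)CC[C@]3(C)CC[C@]12C | intermediate
13 | ring A o-quinone, methyl 2,3,6-trioxo-24-nor-D:A-friedooleana-1(10),4,7-trien-29-oate | O=C1C=C2C(=C(C)C1=O)C(=O)C=C1[C@@]2(C)CC[C@@]2(C)[C@@H]3C[C@](C)(C(=O)OC)CC[C@]3(C)CC[C@]12C | intermediate
14 | cycloadduct alkenyl triflate: compound 15 with the guaiane C4 methyl replaced by OSO2CF3, all stereocentres as in 15 | C=C(C)[C@H]1CC[C@@H](C)[C@@]23CC=C(OS(=O)(=O)C(F)(F)F)[C@]2(C1)Oc1cc2c(c(C)c1O3)C(=O)C=C1[C@@]2(C)CC[C@@]2(C)[C@@H]3C[C@](C)(C(=O)OC)CC[C@]3(C)CC[C@]12C | intermediate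
15 | CNP0317749.2 (O-3 on guaiane C1, O-2 on guaiane C5, cis-dioxy ring fusion anti to the C10 methyl and C7 isopropenyl) | C=C(C)[C@H]1CC[C@@H](C)[C@@]23CC=C(C)[C@]2(C1)Oc1cc2c(c(C)c1O3)C(=O)C=C1[C@@]2(C)CC[C@@]2(C)[C@@H]3C[C@](C)(C(=O)OC)CC[C@]3(C)CC[C@]12C | target

## Step count and risks

Total steps: 12. Longest linear sequence: 8 (1 → 15 through steps 1–6, 11 and 12); the triterpene branch 8 → 12 is 4 steps and joins at step 11.

Step 11 (hetero-Diels–Alder) is the most likely to fail. The triflate-bearing diene may react too slowly with 13, and the regiochemistry (O-3 to C1) and facial selectivity rest on argument, not precedent. The fallback sets out from 7 and comes back at 15, skipping 14 and step 12. Coupling of 7 with MeMgBr under Fe(acac)3 catalysis (THF/NMP, −30 °C) gives the free triene (4R,7S)-1,4-dimethyl-7-(prop-1-en-2-yl)-3,4,5,6,7,8-hexahydroazulene F4. It is kept below 0 °C to suppress 1,5-hydrogen shifts and added at −78 °C to the filtered solution of 13. The more electron-rich cyclopentadiene reacts faster and gives 15 directly, at the price of possible competition from its now unprotected C3=C4 bond.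

Step 5 (palladium homoenolate ring closure) is second. β-Hydride elimination of the homoenolate or ring expansion of the vinylcyclopropanol could outrun reductive elimination. The fallback sets out from 5 and comes back at 6. Et2Zn (toluene, 0 °C) opens the cyclopropanol to its zinc homoenolate, and an I2 quench at −78 °C gives the β-iodo ketone (4S,7R)-2-(3-iodopropanoyl)-7-methyl-4-(prop-1-en-2-yl)cyclohept-1-en-1-yl trifluoromethanesulfonate F3. Intramolecular nickel-catalysed reductive cross-electrophile coupling of the alkyl iodide with the vinyl triflate (NiBr2(dme), 4,4′-di-tert-butyl-2,2′-bipyridine, Zn, DMA, rt) then closes the same C1–C2 bond to give 6.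

Step 4 (Kulinkovich reaction on a β-triflyloxy enoate) is third. The Grignard reagent may attack the vinylogous triflate, or the conjugated ester may react sluggishly. The fallback sets out from 4 and comes back at 6, skipping 5.
- Negishi coupling of 4 with the zinc homoenolate BrZnCH2CH2CO2Et (Pd(PPh3)4, THF, 50 °C) gives the diester ethyl (3R,6S)-2-(3-ethoxy-3-oxopropyl)-3-methyl-6-(prop-1-en-2-yl)cyclohept-1-ene-1-carboxylate F1.
- Dieckmann condensation (KOtBu, THF, 0 °C) gives the bicyclic β-keto ester ethyl (4R,7S)-4-methyl-1-oxo-7-(prop-1-en-2-yl)-1,2,3,4,5,6,7,8-octahydroazulene-2-carboxylate F2.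
- Krapcho dealkoxycarbonylation (LiCl, wet DMSO, 130 °C) gives 6.

## Further compounds

F1 | step 4 | ethyl (3R,6S)-2-(3-ethoxy-3-oxopropyl)-3-methyl-6-(prop-1-en-2-yl)cyclohept-1-ene-1-carboxylate | CCOC(=O)CCC1=C(C(=O)OCC)C[C@@H](C(C)=C)CC[C@H]1C
F2 | step 4 | ethyl (4R,7S)-4-methyl-1-oxo-7-(prop-1-en-2-yl)-1,2,3,4,5,6,7,8-octahydroazulene-2-carboxylate (C2 epimers) | CCOC(=O)C1CC2=C(C[C@@H](C(C)=C)CC[C@H]2C)C1=O
F3 | step 5 | (4S,7R)-2-(3-iodopropanoyl)-7-methyl-4-(prop-1-en-2-yl)cyclohept-1-en-1-yl trifluoromethanesulfonate | ICCC(=O)C1=C(OS(=O)(=O)C(F)(F)F)[C@H](C)CC[C@H](C(C)=C)C1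
F4 | step 11 | (4R,7S)-1,4-dimethyl-7-(prop-1-en-2-yl)-3,4,5,6,7,8-hexahydroazulene | CC1=CCC2=C1C[C@@H](C(C)=C)CC[C@H]2C
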